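## Retrosynthetic overview

1. Target ⇐ O‑demethylation of its 4‑O‑methyl ether, the (Z)‑5‑alkylidene methyl tetronate.
2. Butenolide ring (the only ring made; the furan is bought) ⇐ ring C4–C5 bond from β‑lithiated methyl (E)‑3‑methoxy‑2‑methylacrylate, a β‑acylvinyl anion that is a masked acyl anion at C4, and a C5 α‑chloro aldehyde. Lactonisation and loss of HCl in the same flask set the Z‑olefin.
3. α‑Chloro aldehyde ⇐ copper‑catalysed asymmetric conjugate addition of the side‑chain Grignard reagent to methyl crotonate (sets C2′), enolate chlorination, partial reduction.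
4. (E,E)‑Diene ⇐ Suzuki coupling of an E‑vinyl iodide (carboalumination of 5‑chloropent‑1‑yne) with an E‑vinylboronate.
5. Vinylboronate ⇐ (S)‑β‑citronellene (C10′ from the chiral pool): selective ozonolysis, iodide, Negishi coupling with 3‑bromofuran, cross‑metathesis.

Assumption: methyl (2E)‑3‑methoxy‑2‑methylprop‑2‑enoate and (S)‑β‑citronellene of high ee are taken as catalogue compounds; primes (C1′–C13′) number the side chain from the ylidene carbon, as in the name of the target.

## Route

Step 1
Reactants: 1 (3S)-3,7-dimethylocta-1,6-diene [(S)-β-citronellene]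
Product: 3 (4S)-4-methylhex-5-en-1-ol, via aldehyde 2 (not isolated)
Conditions: O3 (1 equiv, Sudan Red 7B end-point), CH2Cl2–MeOH, −78 °C; then NaBH4, −78 °C → rt
Reagents that add atoms: ozone, [O-][O+]=O
Why: Chemoselective ozonolysis with reductive work-up, in which ozone cleaves the electron-rich trisubstituted alkene much faster than the terminal vinyl group and borohydride reduces aldehyde 2 to the alcohol, the C4 stereocentre (future C10′, S) being taken unchanged from the chiral pool.

Step 2
Reactants: 3 (4S)-4-methylhex-5-en-1-ol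
Product: 4 (3S)-6-iodo-3-methylhex-1-ene
Conditions: I2, PPh3, imidazole, CH2Cl2, 0 °C → rt
Reagents that add atoms: iodine, II
Why: Appel iodination, an SN2 displacement of the alkoxyphosphonium ion by iodide at the primary carbon that leaves the remote stereocentre untouched.

Step 3
Reactants: 4 (3S)-6-iodo-3-methylhex-1-ene; 5 3-bromofuran
Product: 7 3-[(4S)-4-methylhex-5-en-1-yl]furan, via alkylzinc iodide 6 (not isolated)
Conditions: Zn dust, LiCl, THF, 40 °C; then 5, Pd(OAc)2 (2 mol%), SPhos (4 mol%), THF, rt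
Reagents that add atoms: zinc, [Zn] (held only in 6)
Why: Negishi sp3–sp2 cross-coupling, in which LiCl-assisted zinc insertion gives the primary alkylzinc iodide that couples with 3-bromofuran under palladium–biarylphosphine catalysis without affecting the terminal alkene or the stereocentre.

Step 4
Reactants: 7 3-[(4S)-4-methylhex-5-en-1-yl]furan; 8 4,4,5,5-tetramethyl-2-vinyl-1,3,2-dioxaborolane
Product: 9 2-[(1E,3S)-6-(furan-3-yl)-3-methylhex-1-en-1-yl]-4,4,5,5-tetramethyl-1,3,2-dioxaborolane
Conditions: 8 (3 equiv), second-generation Hoveyda–Grubbs catalyst RuCl2(H2IMes)(=CH-C6H4-2-OiPr) (5 mol%), CH2Cl2, 40 °C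
Reagents that add atoms: none
Why: Olefin cross-metathesis with loss of ethene, in which the bulky pinacolboryl group enforces the E-alkenylboronate and the allylic stereocentre is not involved.

Step 5
Reactants: 10 5-chloropent-1-yne
Product: 12 (1E)-5-chloro-1-iodo-2-methylpent-1-ene, via alkenylalane 11 (not isolated)
Conditions: AlMe3 (2 equiv), Cp2ZrCl2 (10 mol%), H2O (1 equiv), CH2Cl2, −20 °C; then I2, THF, −20 → 0 °C
Reagents that add atoms: trimethylaluminium, C[Al](C)C; iodine, II
Why: Negishi zirconium-catalysed carboalumination, a syn addition of methyl and aluminium across the terminal alkyne that places methyl on the internal carbon, followed by iodinolysis of the C–Al bond with retention to give the E-trisubstituted vinyl iodide (future C6′=C7′).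

Step 6
Reactants: 9 2-[(1E,3S)-6-(furan-3-yl)-3-methylhex-1-en-1-yl]-4,4,5,5-tetramethyl-1,3,2-dioxaborolane; 12 (1E)-5-chloro-1-iodo-2-methylpent-1-ene
Product: 13 3-[(4S,5E,7E)-11-chloro-4,8-dimethylundeca-5,7-dien-1-yl]furan
Conditions: Pd(PPh3)4 (5 mol%), K3PO4 (aq), THF, 50 °C
Reagents that add atoms: none
Why: Suzuki–Miyaura coupling of two geometrically defined alkenyl partners with retention at both gives the (E,E)-diene, the primary alkyl chloride being inert to oxidative addition under these conditions.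

Step 7
Reactants: 13 3-[(4S,5E,7E)-11-chloro-4,8-dimethylundeca-5,7-dien-1-yl]furan; 14 methyl (2E)-but-2-enoate
Product: 17 methyl (2RS,3R,7E,9E,11S)-2-chloro-14-(furan-3-yl)-3,7,11-trimethyltetradeca-7,9-dienoate, via Grignard reagent 15 (not isolated), via magnesium enolate 16 (not isolated)
Conditions: Mg, MgBr2·OEt2, 2-MeTHF, 60 °C; then 14, CuBr·SMe2 (5 mol%), (S,R)-Josiphos (C5H5)Fe[C5H3(PPh2)CH(CH3)PCy2] (6 mol%), tBuOMe, −75 °C; then NCS, −75 → −20 °C
Reagents that add atoms: magnesium, [Mg] (held only in 15 and 16); N-chlorosuccinimide, O=C1CCC(=O)N1Cl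
Why: Copper-catalysed asymmetric conjugate addition of the Grignard reagent to the crotonate, in which the chiral ferrocenyl diphosphine (the Josiphos antipode that gives 3R, to be confirmed on a model run) selects the enoate face and so sets the C3 methyl stereocentre (future C2′), followed by chlorination of the magnesium enolate in a tandem conjugate addition–enolate trapping, the C2 configuration being irrelevant because this carbon becomes sp2.

Step 8
Reactants: 17 methyl (2RS,3R,7E,9E,11S)-2-chloro-14-(furan-3-yl)-3,7,11-trimethyltetradeca-7,9-dienoate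
Product: 18 (2RS,3R,7E,9E,11S)-2-chloro-14-(furan-3-yl)-3,7,11-trimethyltetradeca-7,9-dienal
Conditions: iBu2AlH (DIBAL-H, 1.1 equiv), CH2Cl2, −78 °C; then MeOH, aq KNaC4H4O6 (Rochelle salt)
Reagents that add atoms: none
Why: Partial ester reduction with diisobutylaluminium hydride, which stops at the tetrahedral aluminium hemiacetal at −78 °C and releases the α-chloro aldehyde on work-up without touching the C3 stereocentre.

Step 9
Reactants: 18 (2RS,3R,7E,9E,11S)-2-chloro-14-(furan-3-yl)-3,7,11-trimethyltetradeca-7,9-dienal; 19 methyl (2E)-3-methoxy-2-methylprop-2-enoate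
Product: 22 (5Z)-5-[(2R,6E,8E,10S)-13-(furan-3-yl)-2,6,10-trimethyltrideca-6,8-dien-1-ylidene]-4-methoxy-3-methylfuran-2(5H)-one, via lithioacrylate 20 (not isolated), via chlorolactone 21 (not isolated)
Conditions: 19 (1.2 equiv), LiN(iPr)2 (LDA, 1.2 equiv), THF, −95 °C; 18, −95 → −20 °C; then Me3SiCl, DBU, −20 °C → rt
Reagents that add atoms: lithium diisopropylamide, [Li+].CC(C)[N-]C(C)C (lithium held only in 20)
Why: Proposed new method: chelation-directed β-lithiation of 19 gives vinyllithium 20, a β-acylvinyl anion that is also a masked acyl anion for ring C4, so that its 1,2-addition to the aldehyde carbon of 18 (ring C5) joins two carbons that are both acceptor sites, the resulting alkoxide lactonises onto the cis ester to give 21 (the known tetronate synthesis from β-lithio-β-alkoxyacrylates and aldehydes), Me3SiCl then removes the liberated LiOMe, and DBU deprotonates the acidic C5–H and expels the β-chloride (E1cB; closest known reaction type: base-induced elimination of 5-(1-sulfonyloxyalkyl)tetronates to 5-ylidene tetronates), giving the thermodynamically preferred Z-alkylidene with the side chain anti to the 4-methoxy group while the non-acidic C2′–H stereocentre is untouched.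

Step 10
Reactants: 22 (5Z)-5-[(2R,6E,8E,10S)-13-(furan-3-yl)-2,6,10-trimethyltrideca-6,8-dien-1-ylidene]-4-methoxy-3-methylfuran-2(5H)-one
Product: 23 (5Z)-5-[(2R,6E,8E,10S)-13-(furan-3-yl)-2,6,10-trimethyltrideca-6,8-dien-1-ylidene]-4-hydroxy-3-methylfuran-2(5H)-one
Conditions: n-PrSH, n-BuLi, HMPA, 20 °C; then 1 M HCl
Reagents that add atoms: none
Why: SN2 O-demethylation of the vinylogous carbonate by the soft thiolate in a dipolar aprotic solvent (the tetronate anion is the leaving group) followed by acidification, conditions under which the Z-olefin, the diene, the furan and both stereocentres are unchanged.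

## Compound list

1 | (3S)-3,7-dimethylocta-1,6-diene [(S)-β-citronellene] | C=C[C@@H](C)CCC=C(C)C | starting material
2 | (4S)-4-methylhex-5-enal | C=C[C@@H](C)CCC=O | intermediate
3 | (4S)-4-methylhex-5-en-1-ol | C=C[C@@H](C)CCCO | intermediate
4 | (3S)-6-iodo-3-methylhex-1-ene | C=C[C@@H](C)CCCI | intermediate
5 | 3-bromofuran | Brc1ccoc1 | starting material
6 | [(4S)-4-methylhex-5-en-1-yl]zinc iodide | C=C[C@@H](C)CCC[Zn]I | intermediate
7 | 3-[(4S)-4-methylhex-5-en-1-yl]furan | C=C[C@@H](C)CCCc1ccoc1 | intermediate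
8 | 4,4,5,5-tetramethyl-2-vinyl-1,3,2-dioxaborolane | C=CB1OC(C)(C)C(C)(C)O1 | starting material
9 | 2-[(1E,3S)-6-(furan-3-yl)-3-methylhex-1-en-1-yl]-4,4,5,5-tetramethyl-1,3,2-dioxaborolane | CC1(C)OB(/C=C/[C@@H](C)CCCc2ccoc2)OC1(C)C | intermediate
10 | 5-chloropent-1-yne | C#CCCCCl | starting material
11 | [(1E)-5-chloro-2-methylpent-1-en-1-yl]dimethylalumane | ClCCC/C(C)=C/[Al](C)C | intermediate
12 | (1E)-5-chloro-1-iodo-2-methylpent-1-ene | ClCCC/C(C)=C/I | intermediate
13 | 3-[(4S,5E,7E)-11-chloro-4,8-dimethylundeca-5,7-dien-1-yl]furan | ClCCC/C(C)=C/C=C/[C@@H](C)CCCc1ccoc1 | intermediate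
14 | methyl (2E)-but-2-enoate (methyl crotonate) | C/C=C/C(=O)OC | starting material
15 | [(4E,6E,8S)-11-(furan-3-yl)-4,8-dimethylundeca-4,6-dien-1-yl]magnesium chloride | Cl[Mg]CCC/C(C)=C/C=C/[C@@H](C)CCCc1ccoc1 | intermediate
16 | chloromagnesium enolate of methyl (3R,7E,9E,11S)-14-(furan-3-yl)-3,7,11-trimethyltetradeca-7,9-dienoate | COC(O[Mg]Cl)=C[C@H](C)CCC/C(C)=C/C=C/[C@@H](C)CCCc1ccoc1 | intermediate
17 | methyl (2RS,3R,7E,9E,11S)-2-chloro-14-(furan-3-yl)-3,7,11-trimethyltetradeca-7,9-dienoate | COC(=O)C(Cl)[C@H](C)CCC/C(C)=C/C=C/[C@@H](C)CCCc1ccoc1 | intermediate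
18 | (2RS,3R,7E,9E,11S)-2-chloro-14-(furan-3-yl)-3,7,11-trimethyltetradeca-7,9-dienal | O=CC(Cl)[C@H](C)CCC/C(C)=C/C=C/[C@@H](C)CCCc1ccoc1 | intermediate
19 | methyl (2E)-3-methoxy-2-methylprop-2-enoate | CO/C=C(C)/C(=O)OC | starting material
20 | methyl (2E)-3-lithio-3-methoxy-2-methylprop-2-enoate | CO/C([Li])=C(C)/C(=O)OC | intermediate
21 | 5-[(1RS,2R,6E,8E,10S)-1-chloro-13-(furan-3-yl)-2,6,10-trimethyltrideca-6,8-dien-1-yl]-4-methoxy-3-methylfuran-2(5H)-one (C5 epimers) | CC1=C(OC)C(C(Cl)[C@H](C)CCC/C(C)=C/C=C/[C@@H](C)CCCc2ccoc2)OC1=O | intermediate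
22 | (5Z)-5-[(2R,6E,8E,10S)-13-(furan-3-yl)-2,6,10-trimethyltrideca-6,8-dien-1-ylidene]-4-methoxy-3-methylfuran-2(5H)-one | CC1=C(OC)/C(=C/[C@H](C)CCC/C(C)=C/C=C/[C@@H](C)CCCc2ccoc2)OC1=O | intermediate
23 | (5Z)-5-[(2R,6E,8E,10S)-13-(furan-3-yl)-2,6,10-trimethyltrideca-6,8-dien-1-ylidene]-4-hydroxy-3-methylfuran-2(5H)-one | CC1=C(O)/C(=C/[C@H](C)CCC/C(C)=C/C=C/[C@@H](C)CCCc2ccoc2)OC1=O | target

## Step count and risks

Total: 10 steps. Longest linear sequence: 9 steps (steps 1, 2, 3, 4, 6, 7, 8, 9, 10; step 5 is the side branch).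

The three steps most likely to fail:

**Step 9.** The chlorohydrin alkoxide may close to the epoxide instead of lactonising, and methoxide may open the enol lactone 22. The fallback sets out from 13 and comes back at 22. Grignard reagent 15 is added to 14 under the same copper catalysis but without chlorination, giving methyl (3R,7E,9E,11S)-14-(furan-3-yl)-3,7,11-trimethyltetradeca-7,9-dienoate F1. Reduction with iBu2AlH at −78 °C gives (3R,7E,9E,11S)-14-(furan-3-yl)-3,7,11-trimethyltetradeca-7,9-dienal F2. Addition of 20 with lactonisation gives 5-[(2R,6E,8E,10S)-13-(furan-3-yl)-2,6,10-trimethyltrideca-6,8-dien-1-yl]-4-methoxy-3-methylfuran-2(5H)-one F3. Deprotonation at C5 with LiN(iPr)2 and trapping with PhSeBr gives 5-[(2R,6E,8E,10S)-13-(furan-3-yl)-2,6,10-trimethyltrideca-6,8-dien-1-yl]-4-methoxy-3-methyl-5-(phenylselanyl)furan-2(5H)-one F4. H2O2–pyridine at 0 °C then triggers selenoxide syn-elimination, for which only the C1′ hydrogens are available, to give 22. The same reversed-polarity C4–C5 bond formation is kept; only the way the olefin is introduced changes.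

**Step 7.** The chloride-derived Grignard reagent may give a lower ee than bromide-derived ones, and the enolate chlorination may be incomplete. The fallback sets out from 13 and comes back at 17, taking C2′ from the chiral pool instead of from the catalyst. Grignard reagent 15 opens (4R)-4-methyloxetan-2-one at C4 with inversion under CuBr·SMe2 catalysis (SN2 alkyl–oxygen cleavage) to give (3R,7E,9E,11S)-14-(furan-3-yl)-3,7,11-trimethyltetradeca-7,9-dienoic acid F5. Its dianion (LiN(iPr)2, 2.2 equiv) is chlorinated with CCl4 to give (2RS,3R,7E,9E,11S)-2-chloro-14-(furan-3-yl)-3,7,11-trimethyltetradeca-7,9-dienoic acid F6, and Me3SiCHN2 esterifies it to 17.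

**Step 4.** Cross-metathesis of the α-branched alkene may be slow, and ruthenium hydride-induced alkene migration would erode C10′. The fallback sets out from 7 and comes back at 13. Lemieux–Johnson cleavage (K2OsO4·2H2O catalytic, NaIO4, 2,6-lutidine; the terminal alkene is osmylated faster than the furan) gives (2S)-5-(furan-3-yl)-2-methylpentanal F7. Takai olefination (CrCl2, CHI3, THF) gives 3-[(4S,5E)-6-iodo-4-methylhex-5-en-1-yl]furan F8. Alkenylalane 11, generated from 10 as in step 5, is then coupled directly with F8 (Pd(PPh3)4, ZnCl2) to give 13, which also makes 9 and 12 unnecessary.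

## Further compounds

F1 | step 9 | methyl (3R,7E,9E,11S)-14-(furan-3-yl)-3,7,11-trimethyltetradeca-7,9-dienoate | COC(=O)C[C@H](C)CCC/C(C)=C/C=C/[C@@H](C)CCCc1ccoc1
F2 | step 9 | (3R,7E,9E,11S)-14-(furan-3-yl)-3,7,11-trimethyltetradeca-7,9-dienal | O=CC[C@H](C)CCC/C(C)=C/C=C/[C@@H](C)CCCc1ccoc1
F3 | step 9 | 5-[(2R,6E,8E,10S)-13-(furan-3-yl)-2,6,10-trimethyltrideca-6,8-dien-1-yl]-4-methoxy-3-methylfuran-2(5H)-one | CC1=C(OC)C(C[C@H](C)CCC/C(C)=C/C=C/[C@@H](C)CCCc2ccoc2)OC1=O
F4 | step 9 | 5-[(2R,6E,8E,10S)-13-(furan-3-yl)-2,6,10-trimethyltrideca-6,8-dien-1-yl]-4-methoxy-3-methyl-5-(phenylselanyl)furan-2(5H)-one | CC1=C(OC)C(C[C@H](C)CCC/C(C)=C/C=C/[C@@H](C)CCCc2ccoc2)([Se]c2ccccc2)OC1=O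
F5 | step 7 | (3R,7E,9E,11S)-14-(furan-3-yl)-3,7,11-trimethyltetradeca-7,9-dienoic acid | OC(=O)C[C@H](C)CCC/C(C)=C/C=C/[C@@H](C)CCCc1ccoc1
F6 | step 7 | (2RS,3R,7E,9E,11S)-2-chloro-14-(furan-3-yl)-3,7,11-trimethyltetradeca-7,9-dienoic acid | OC(=O)C(Cl)[C@H](C)CCC/C(C)=C/C=C/[C@@H](C)CCCc1ccoc1
F7 | step 4 | (2S)-5-(furan-3-yl)-2-methylpentanal | O=C[C@@H](C)CCCc1ccoc1
F8 | step 4 | 3-[(4S,5E)-6-iodo-4-methylhex-5-en-1-yl]furan | I/C=C/[C@@H](C)CCCc1ccoc1
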